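## Retrosynthetic overview
1. Ester C–O bond: gentiside F ⇒ (S)-16-methyloctadecan-1-ol + 2,3-bis(benzyloxy)benzoic acid. The catechol is unmasked last by hydrogenolysis.
2. Key C–C bond C12–C13 (target numbering: C1 = OCH2, C16 = stereocentre): saturated chain ⇒ C14 ketone ⇒ C12=C13 enone ⇒ β-hydroxy ketone ⇒ intermolecular lithium-enolate aldol of (S)-4-methylhexan-2-one with 12-(benzyloxy)dodecanal.
3. (S)-4-Methylhexan-2-one ⇒ (S)-2-methylbutyl Grignard reagent + Weinreb acetamide ⇒ (S)-2-methylbutan-1-ol, the chiral-pool source of the only stereocentre.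
4. 12-(Benzyloxy)dodecanal ⇒ dodecane-1,12-diol (monobenzylation, oxidation). The protected acid ⇒ 2,3-dihydroxybenzoic acid.
5. Rings: none is formed. The single benzene ring is bought in with 2,3-dihydroxybenzoic acid.

Assumption: commercial (S)-(−)-2-methylbutan-1-ol of at least 98% ee is used, so the optical purity of the target equals that of this starting material.

## Route

Step 1
Reactants: 1 (S)-2-methylbutan-1-ol
Product: 2 (S)-2-methylbutyl 4-methylbenzenesulfonate
Conditions: TsCl (1.2 equiv), Et3N (1.5 equiv), DMAP (0.1 equiv), CH2Cl2, 0 °C to rt, 12 h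
Reagents that add atoms: 4-toluenesulfonyl chloride (TsCl), Cc1ccc(cc1)S(=O)(=O)Cl
Why: Tosylation (O-sulfonylation) of the primary alcohol takes place at oxygen only, so the S stereocentre (future C16) is carried over untouched from the chiral pool.

Step 2
Reactants: 2 (S)-2-methylbutyl 4-methylbenzenesulfonate
Product: 3 (S)-1-bromo-2-methylbutane
Conditions: LiBr (3 equiv), acetone, reflux, 16 h; pentane/water work-up, distillation
Reagents that add atoms: lithium bromide (LiBr), [Li+].[Br-]
Why: Finkelstein-type SN2 displacement by bromide happens at the primary carbon and not at the neighbouring stereocentre, which stays S without the partial racemisation that acidic bromination can cause.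

Step 3
Reactants: 3 (S)-1-bromo-2-methylbutane; 4 N-methoxy-N-methylacetamide
Product: 7 (S)-4-methylhexan-2-one, via Grignard reagent 5 (not isolated), via magnesium hemiaminal chelate 6 (not isolated)
Conditions: Mg turnings (1.3 equiv), I2 (cat.), Et2O, reflux; then 4 (1.1 equiv), Et2O, 0 °C, 2 h; 1 M HCl quench; distillation
Reagents that add atoms: none
Why: Grignard formation followed by Weinreb ketone synthesis works because chelate 6 does not collapse before the acid quench, so no tertiary alcohol forms, and the stereocentre is β to magnesium and then β to the carbonyl, where it cannot epimerise.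

Step 4
Reactants: 8 dodecane-1,12-diol
Product: 10 12-(benzyloxy)dodecan-1-ol, via sodium monoalkoxide 9 (not isolated)
Conditions: 8 (2.5 equiv), NaH (1.0 equiv), THF/DMF 4:1, 0 °C to rt; BnBr (1.0 equiv), n-Bu4NI (5 mol%), 50 °C, 12 h; excess 8 recovered
Reagents that add atoms: benzyl bromide (BnBr), BrCc1ccccc1
Why: Williamson ether synthesis run with an excess of the symmetrical diol makes the monoether the statistically dominant product, and it separates easily from the polar diol and the non-polar diether.

Step 5
Reactants: 10 12-(benzyloxy)dodecan-1-ol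
Product: 11 12-(benzyloxy)dodecanal
Conditions: TEMPO (10 mol%), PhI(OAc)2 (1.1 equiv), CH2Cl2, rt, 4 h
Reagents that add atoms: none
Why: The TEMPO/PhI(OAc)2 (Piancatelli–Margarita) oxidation stops at the aldehyde in a water-free medium and leaves the benzyl ether alone.

Step 6
Reactants: 7 (S)-4-methylhexan-2-one; 11 12-(benzyloxy)dodecanal
Product: 14 (3S)-18-(benzyloxy)-7-hydroxy-3-methyloctadecan-5-one (about 1:1 epimers at C7), via lithium enolate 12 (not isolated), via lithium aldolate 13 (not isolated)
Conditions: iPr2NH (1.2 equiv), n-BuLi (1.15 equiv), THF, −78 to 0 °C; 7 (1.1 equiv), −78 °C, 45 min; 11 (1.0 equiv), −78 °C, 1 h; AcOH/THF quench at −78 °C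
Reagents that add atoms: none
Why: In this directed intermolecular aldol addition LiN(iPr)2 deprotonates the free methyl group rather than the CH2 next to the branch, and the preformed kinetic enolate 12 adds to the aldehyde faster than it transfers a proton, which forms the C12–C13 bond, while the new carbinol centre is stereorandom but is erased in step 7 and C16 is not touched.

Step 7
Reactants: 14 (3S)-18-(benzyloxy)-7-hydroxy-3-methyloctadecan-5-one
Product: 16 (3S,6E)-18-(benzyloxy)-3-methyloctadec-6-en-5-one, via β-mesyloxy ketone 15 (not isolated)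
Conditions: MsCl (1.5 equiv), Et3N (5 equiv), CH2Cl2, 0 °C to rt, 4 h
Reagents that add atoms: none
Why: Mesylation followed by E1cB elimination of the β-mesyloxy ketone completes the aldol condensation, gives the conjugated E-enone from both carbinol epimers and does not involve the stereocentre on the other side of the carbonyl.

Step 8
Reactants: 16 (3S,6E)-18-(benzyloxy)-3-methyloctadec-6-en-5-one
Product: 18 (S)-18-hydroxy-3-methyloctadecan-5-one, via saturated keto benzyl ether 17 (not isolated)
Conditions: H2 (1 atm), 10% Pd/C, EtOH/EtOAc 1:1, rt, 16 h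
Reagents that add atoms: none
Why: Catalytic hydrogenation saturates the conjugated C=C first and then hydrogenolyses the benzyl ether, whereas an aliphatic ketone is inert to Pd/C at 1 atm.

Step 9
Reactants: 18 (S)-18-hydroxy-3-methyloctadecan-5-one
Product: 20 (S)-16-methyloctadecan-1-ol, via hydrazone 19 (not isolated)
Conditions: N2H4·H2O (10 equiv), KOH (6 equiv), diethylene glycol, 130 °C, 2 h; distil off H2O/N2H4; 200 °C, 4 h
Reagents that add atoms: none
Why: In the Wolff–Kishner reduction (Huang-Minlon procedure) hydrazone 19 loses N2 under hot KOH and C=O becomes CH2, the primary alcohol is inert, and the stereocentre is β to the carbonyl and therefore cannot be enolised.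

Step 10
Reactants: 21 2,3-dihydroxybenzoic acid
Product: 22 benzyl 2,3-bis(benzyloxy)benzoate
Conditions: BnBr (3.5 equiv), K2CO3 (5 equiv), DMF, 60 °C, 16 h
Reagents that add atoms: benzyl bromide (BnBr), BrCc1ccccc1
Why: Exhaustive SN2 O-benzylation (Williamson ether synthesis plus carboxylate alkylation) caps both phenols and the acid in one operation, which avoids any selectivity problem.

Step 11
Reactants: 22 benzyl 2,3-bis(benzyloxy)benzoate
Product: 24 2,3-bis(benzyloxy)benzoic acid, via sodium carboxylate 23 (not isolated)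
Conditions: 5 M aq NaOH (5 equiv), MeOH/1,4-dioxane, reflux, 4 h; then 2 M HCl to pH 2
Reagents that add atoms: sodium hydroxide (NaOH), [Na+].[OH-]
Why: Saponification (BAc2 ester hydrolysis) cleaves only the benzyl ester, because aryl benzyl ethers are stable to hydroxide.

Step 12
Reactants: 20 (S)-16-methyloctadecan-1-ol; 24 2,3-bis(benzyloxy)benzoic acid
Product: 26 (S)-16-methyloctadecyl 2,3-bis(benzyloxy)benzoate, via O-acylisourea 25 (not isolated)
Conditions: 24 (1.1 equiv), DCC (1.2 equiv), DMAP (0.2 equiv), CH2Cl2, 0 °C to rt, 12 h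
Reagents that add atoms: none
Why: Steglich esterification of an unhindered primary alcohol is fast under DMAP catalysis, which outruns N-acylurea formation, and with both phenols masked no competing aryl ester or oligomer can form.

Step 13
Reactants: 26 (S)-16-methyloctadecyl 2,3-bis(benzyloxy)benzoate
Product: 27 gentiside F [(S)-16-methyloctadecyl 2,3-dihydroxybenzoate]
Conditions: H2 (1 atm), 10% Pd/C, EtOAc/EtOH 1:1, rt, 6 h
Reagents that add atoms: none
Why: Neutral catalytic hydrogenolysis removes both aryl benzyl ethers while the non-benzylic alkyl ester, the arene and the remote S stereocentre are inert.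

## Compound list
1 | (S)-2-methylbutan-1-ol | CC[C@H](C)CO | starting material
2 | (S)-2-methylbutyl 4-methylbenzenesulfonate | CC[C@H](C)COS(=O)(=O)c1ccc(C)cc1 | intermediate
3 | (S)-1-bromo-2-methylbutane | CC[C@H](C)CBr | intermediate
4 | N-methoxy-N-methylacetamide | CC(=O)N(C)OC | starting material
5 | [(S)-2-methylbutyl]magnesium bromide | CC[C@H](C)C[Mg]Br | intermediate
6 | bromomagnesium (4S)-2-[methoxy(methyl)amino]-4-methylhexan-2-olate (tetrahedral chelate, C2 undefined) | CC[C@H](C)CC(C)(O[Mg]Br)N(C)OC | intermediate
7 | (S)-4-methylhexan-2-one | CC[C@H](C)CC(C)=O | intermediate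
8 | dodecane-1,12-diol | OCCCCCCCCCCCCO | starting material
9 | sodium 12-hydroxydodecan-1-olate | [Na+].[O-]CCCCCCCCCCCCO | intermediate
10 | 12-(benzyloxy)dodecan-1-ol | OCCCCCCCCCCCCOCc1ccccc1 | intermediate
11 | 12-(benzyloxy)dodecanal | O=CCCCCCCCCCCCOCc1ccccc1 | intermediate
12 | lithium (S)-4-methylhex-1-en-2-olate | [Li+].CC[C@H](C)CC(=C)[O-] | intermediate
13 | lithium (16S)-1-(benzyloxy)-16-methyl-14-oxooctadecan-12-olate (C12 epimers) | [Li+].CC[C@H](C)CC(=O)CC([O-])CCCCCCCCCCCOCc1ccccc1 | intermediate
14 | (3S)-18-(benzyloxy)-7-hydroxy-3-methyloctadecan-5-one (C7 epimers) | CC[C@H](C)CC(=O)CC(O)CCCCCCCCCCCOCc1ccccc1 | intermediate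
15 | (16S)-1-(benzyloxy)-16-methyl-14-oxooctadecan-12-yl methanesulfonate (C12 epimers) | CC[C@H](C)CC(=O)CC(OS(C)(=O)=O)CCCCCCCCCCCOCc1ccccc1 | intermediate
16 | (3S,6E)-18-(benzyloxy)-3-methyloctadec-6-en-5-one | CC[C@H](C)CC(=O)/C=C/CCCCCCCCCCCOCc1ccccc1 | intermediate
17 | (S)-18-(benzyloxy)-3-methyloctadecan-5-one | CC[C@H](C)CC(=O)CCCCCCCCCCCCCOCc1ccccc1 | intermediate
18 | (S)-18-hydroxy-3-methyloctadecan-5-one | CC[C@H](C)CC(=O)CCCCCCCCCCCCCO | intermediate
19 | (S)-14-hydrazinylidene-16-methyloctadecan-1-ol | CC[C@H](C)CC(=NN)CCCCCCCCCCCCCO | intermediate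
20 | (S)-16-methyloctadecan-1-ol | CC[C@H](C)CCCCCCCCCCCCCCCO | intermediate
21 | 2,3-dihydroxybenzoic acid | OC(=O)c1cccc(O)c1O | starting material
22 | benzyl 2,3-bis(benzyloxy)benzoate | O=C(OCc1ccccc1)c1cccc(OCc2ccccc2)c1OCc1ccccc1 | intermediate
23 | sodium 2,3-bis(benzyloxy)benzoate | [Na+].[O-]C(=O)c1cccc(OCc2ccccc2)c1OCc1ccccc1 | intermediate
24 | 2,3-bis(benzyloxy)benzoic acid | OC(=O)c1cccc(OCc2ccccc2)c1OCc1ccccc1 | intermediate
25 | O-[2,3-bis(benzyloxy)benzoyl]-N,N'-dicyclohexylisourea | O=C(OC(=NC1CCCCC1)NC1CCCCC1)c1cccc(OCc2ccccc2)c1OCc1ccccc1 | intermediate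
26 | (S)-16-methyloctadecyl 2,3-bis(benzyloxy)benzoate | CC[C@H](C)CCCCCCCCCCCCCCCOC(=O)c1cccc(OCc2ccccc2)c1OCc1ccccc1 | intermediate
27 | gentiside F, (S)-16-methyloctadecyl 2,3-dihydroxybenzoate | CC[C@H](C)CCCCCCCCCCCCCCCOC(=O)c1cccc(O)c1O | target

## Step count and weak points
Total step count: 13.
Longest linear sequence: 9 steps (1, 2, 3, 6, 7, 8, 9, 12, 13).

**Risk 1, step 6 (aldol addition).**
- The lithium enolate may equilibrate, may enolise the aldehyde (leading to self-aldol of 11), or the aldolate may revert on warming.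
- The fallback sets out from 7 (with 11 as partner) and comes back at 14.
- Enolate 12 is trapped at −78 °C with Me3SiCl. The regiochemically pure silyl enol ether (S)-trimethyl[(4-methylhex-1-en-2-yl)oxy]silane F2 is isolated by distillation.
- A Mukaiyama aldol addition of this neutral nucleophile to 11 under TiCl4 (1.0 equiv, CH2Cl2, −78 °C), followed by aqueous work-up, gives 14.
- No strong base ever meets the aldehyde, and the addition is irreversible.

**Risk 2, step 9 (Wolff–Kishner reduction).**
- The conditions are forcing (KOH, 200 °C) and the substrate is waxy and prone to foaming. Azine formation or incomplete reduction is possible.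
- The fallback sets out from 18 and comes back at 20.
- Ethane-1,2-dithiol and BF3·OEt2 in CH2Cl2 at 0 °C to rt convert the ketone into the dithiolane 13-{2-[(2S)-2-methylbutyl]-1,3-dithiolan-2-yl}tridecan-1-ol F3.
- Raney Ni (W-2) in refluxing EtOH (Mozingo reduction) then desulfurises it to 20 under essentially neutral conditions.

**Risk 3, step 4 (monobenzylation).**
- The desymmetrisation is only statistical. The diol dissolves poorly, and the yield on BnBr may stay near 50–60%, with diether as waste.
- The fallback sets out from 8 and comes back at 10.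
- Refluxing 8 with 48% aq HBr in toluene gives 12-bromododecan-1-ol F1 selectively, because the monobromide moves into the toluene layer away from the acid.
- The ether is then made with reversed polarity by displacing the bromide with excess NaOCH2Ph (BnOH 4 equiv, NaH 3 equiv, THF/DMF, 60 °C), which gives 10.

Further compounds
F1 | step 4 | 12-bromododecan-1-ol | OCCCCCCCCCCCCBr
F2 | step 6 | (S)-trimethyl[(4-methylhex-1-en-2-yl)oxy]silane | CC[C@H](C)CC(=C)O[Si](C)(C)C
F3 | step 9 | 13-{2-[(2S)-2-methylbutyl]-1,3-dithiolan-2-yl}tridecan-1-ol | CC[C@H](C)CC1(CCCCCCCCCCCCCO)SCCS1
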